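**Plan**
Rings are lettered A (3,5-dihydroxyphenoxy end), B and C (dibenzofuran), D (dioxin-fused ring), E and F (biaryl), G, and H (terminal trihydroxyphenoxy ring).
Enabling feature: ring B carries para oxygens at C4 (the ring A ether carbon, next to C4a, which bears the furan oxygen) and at C1 (the bay hydroxyl carbon, next to C9b). A third oxygen sits at C3 beside C4. This ortho-alkoxy hydroquinone monoether pattern is what a carbene/alkyne/CO benzannulation across the furan C2–C3 bond of a ring C benzofuran delivers.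
Retrosynthetic cuts, in order: the 15 O-alkyl bonds; the bay C9–O bond of the dioxin; the two aryl–O bonds at ring D (to the ring C oxygen and the ring E oxygen); the A–O–B ether; the three C–C bonds of ring B; the E–F biaryl bond; the F–O–G and G–O–H ethers.
Forward, north half: the ring C benzofuran is made from 2-bromoisovanillin, converted to the chromium carbene, annulated to ring B, then given the ring A ether. South half: H, G and F are joined by Ullmann etherification and Baeyer–Villiger oxidation, and E is added by Negishi coupling.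
Ring D enters as a masked 2,3-difluoroterephthalaldehyde. Its fluorides are displaced in a fixed order (E–H phenol, then A–B–C phenol). A double Baeyer–Villiger oxidation turns both formyl groups into hydroxyls, one of these closes the dioxin onto the bay bromide, and BBr3 finishes.
Stereochemistry: there are no stereocentres, and the E–F axis is formed without control.

Key step: step 7

Remark: the target is drawn without a descriptor for the hindered E–F axis, so the axis is taken as unspecified and is made as the racemate. Dibenzofuran locants used below: ring B = C1–C4, ring C = C6–C9.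

**Route**

Step 1
Reactants: 1 2-bromo-3-hydroxy-4-methoxybenzaldehyde
Product: 3 2-bromo-3,6-dihydroxy-4-methoxybenzaldehyde, via aryl potassium sulfate 2 (not isolated)
Conditions: K2S2O8, aq NaOH, 0 °C to rt; then aq HCl, 80 °C
Reagents that add atoms: potassium peroxodisulfate, [K+].[K+].[O-]S(=O)(=O)OOS(=O)(=O)[O-]
Why: Elbs persulfate oxidation: the phenoxide of 1 attacks the peroxide through its only free para carbon (C6), and the hydroquinone is released from base-stable sulfate 2 only in the acidic second stage, which shields it from alkaline autoxidation.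

Step 2
Reactants: 3 2-bromo-3,6-dihydroxy-4-methoxybenzaldehyde
Product: 4 3-(benzyloxy)-2-bromo-6-hydroxy-4-methoxybenzaldehyde
Conditions: BnBr (1.0 equiv), K2CO3 (1.0 equiv), DMF, rt
Reagents that add atoms: benzyl bromide, BrCc1ccccc1
Why: Williamson etherification under one equivalent of weak base: the C6 hydroxyl is hydrogen-bonded to the formyl group and its anion is delocalised into it, so the C3 phenoxide should be the one benzylated, as in other 2,5-dihydroxybenzaldehydes.

Step 3
Reactants: 4 3-(benzyloxy)-2-bromo-6-hydroxy-4-methoxybenzaldehyde; 5 ethyl diazoacetate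
Product: 7 ethyl 5-(benzyloxy)-4-bromo-6-methoxybenzofuran-3-carboxylate, via hemiacetal 6 (not isolated)
Conditions: HBF4·OEt2 (10 mol %), CH2Cl2, rt; then conc. H2SO4 (cat.), rt, short contact
Reagents that add atoms: none
Why: Acid-catalysed aldehyde/diazoester homologation with 1,2-shift of the electron-rich aryl group gives the 2-aryl-3-oxopropanoate, which the ortho hydroxyl traps as hemiacetal 6 and acid dehydrates to the benzofuran-3-carboxylate, a known one-flask conversion of salicylaldehydes.

Step 4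
Reactants: 7 ethyl 5-(benzyloxy)-4-bromo-6-methoxybenzofuran-3-carboxylate
Product: 8 5-(benzyloxy)-4-bromo-6-methoxybenzofuran-3-carboxylic acid
Conditions: LiOH, THF/MeOH/H2O, 50 °C; then aq HCl
Reagents that add atoms: lithium hydroxide, [Li+].[OH-]
Why: Ester saponification; the aryl bromide and the benzyl and methyl ethers are inert to hydroxide at this temperature.

Step 5
Reactants: 8 5-(benzyloxy)-4-bromo-6-methoxybenzofuran-3-carboxylic acid
Product: 9 5-(benzyloxy)-4-bromo-6-methoxybenzofuran-3-carbonyl chloride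
Conditions: (COCl)2, DMF (cat.), CH2Cl2, 0 °C to rt
Reagents that add atoms: oxalyl chloride, ClC(=O)C(=O)Cl
Why: Acid chloride formation through the chloroiminium catalyst, under conditions that leave the ethers and the furan untouched.

Step 6
Reactants: 9 5-(benzyloxy)-4-bromo-6-methoxybenzofuran-3-carbonyl chloride; 10 Cr(CO)6
Product: 13 pentacarbonyl{[5-(benzyloxy)-4-bromo-6-methoxybenzofuran-3-yl](methoxy)methylidene}chromium, via Na2Cr(CO)5 11 (not isolated), via sodium acylchromate 12 (not isolated)
Conditions: 10, NaC10H8 (2 equiv), THF, −78 °C; 9, −78 to 0 °C; then Me3OBF4, CH2Cl2, 0 °C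
Reagents that add atoms: trimethyloxonium tetrafluoroborate, C[O+](C)C.F[B-](F)(F)F
Why: Acylation of the pentacarbonylchromate dianion followed by O-methylation of the acylate is the acid chloride entry to Fischer alkoxycarbene complexes of zerovalent chromium, and it avoids a 3-lithiobenzofuran, which would ring-open and would not tolerate the bromide.

Step 7
Reactants: 13 pentacarbonyl{[5-(benzyloxy)-4-bromo-6-methoxybenzofuran-3-yl](methoxy)methylidene}chromium; 14 ethoxyacetylene
Product: 16 8-(benzyloxy)-9-bromo-3-ethoxy-1,7-dimethoxydibenzo[b,d]furan-4-ol, via alkenyl(ethoxy)carbene complex 15 (not isolated)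
Conditions: 14 (3 equiv), THF, 45 °C; then hν (λ > 350 nm), CO (1 atm), THF, rt
Reagents that add atoms: none
Why: The nucleophilic terminal carbon of ynol ether 14 bonds to the electrophilic carbene carbon of 13, and formal insertion into the Cr=C bond gives 15, in which the ethoxy-bearing carbon is now the carbene carbon on zerovalent chromium (first C–C bond). Irradiation moves one CO ligand onto that carbon (second C–C bond) to give a chromium-bound dienylketene whose ketene carbon closes onto furan C2 (third C–C bond); enolisation gives the free phenol and the CO atmosphere carries the metal off as Cr(CO)6. The closest known reaction types are the Dötz benzannulation of furyl and benzofuryl alkoxycarbene chromium complexes with alkynes and the photochemical benzannulation of dienyl(alkoxy)carbene chromium complexes to ortho-alkoxyphenols; the light-driven second stage is included because a donor-stabilised carbene such as 15 takes up CO reluctantly on heating alone. Ring B, the only ring formed, closes by a 6π electrocyclisation (six-membered, carbocyclic) across the furan C2–C3 bond, and C2 is the only possible terminus because the other neighbour of C3 is the quaternary C3a. No stereocentre is created. The step needs one alkyne orientation and the phenol rather than the indene, furan or cyclobutenone channels: the polarity of the ynol ether and the usual preference for the larger alkyne substituent beside the CO-derived carbon both place OEt next to the new hydroxyl, an alkoxy (not amino) carbene on chromium in THF favours CO incorporation, light of λ > 350 nm leaves the C–Br bond alone, and the three ring B oxygens emerge distinct as C1–OMe, C3–OEt and free C4–OH.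

Step 8
Reactants: 16 8-(benzyloxy)-9-bromo-3-ethoxy-1,7-dimethoxydibenzo[b,d]furan-4-ol; 17 1-iodo-3,5-dimethoxybenzene
Product: 18 8-(benzyloxy)-9-bromo-4-(3,5-dimethoxyphenoxy)-3-ethoxy-1,7-dimethoxydibenzo[b,d]furan
Conditions: 17 (2 equiv), CuI (10 mol %), picolinic acid (20 mol %), K3PO4, DMSO, 85 °C, Ar
Reagents that add atoms: none
Why: Ullmann-type diaryl ether synthesis with CuI/picolinic acid, a system suited to ortho-flanked phenols; the open iodide 17 should react much faster than the bay bromide of 16, which is shielded by the benzyloxy group and the facing C1 methoxy group.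

Step 9
Reactants: 18 8-(benzyloxy)-9-bromo-4-(3,5-dimethoxyphenoxy)-3-ethoxy-1,7-dimethoxydibenzo[b,d]furan
Product: 19 9-bromo-4-(3,5-dimethoxyphenoxy)-3-ethoxy-1,7-dimethoxydibenzo[b,d]furan-8-ol
Conditions: BCl3, C6HMe5, CH2Cl2, −78 °C
Reagents that add atoms: none
Why: Lewis acid debenzylation with a cation scavenger: at −78 °C BCl3 cleaves only the benzyl ether, pentamethylbenzene intercepts the benzyl cation before it can alkylate ring A, and the bromide, which hydrogenolysis would endanger, is kept.

Step 10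
Reactants: 20 2,3-difluoro-6-methoxybenzaldehyde
Product: 21 2-(2,3-difluoro-6-methoxyphenyl)-1,3-dioxolane
Conditions: HOCH2CH2OH, TsOH (cat.), toluene, reflux (Dean–Stark)
Reagents that add atoms: ethylene glycol, OCCO
Why: Acid-catalysed acetalisation masks the formyl group so that it neither reacts with the organolithium of step 11 nor activates the neighbouring fluoride in step 21.

Step 11
Reactants: 21 2-(2,3-difluoro-6-methoxyphenyl)-1,3-dioxolane
Product: 23 4-(1,3-dioxolan-2-yl)-2,3-difluoro-5-methoxybenzaldehyde, via aryllithium 22 (not isolated)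
Conditions: s-BuLi, THF, −78 °C; DMF, −78 to 0 °C; aq NH4Cl
Reagents that add atoms: N,N-dimethylformamide, CN(C)C=O
Why: Directed ortho-lithiation and formylation: the proton next to fluorine (phenyl C4 of 21) is the most acidic ring proton, and at −78 °C the aryllithium is trapped by DMF before it can lose LiF.

Step 12
Reactants: 24 2,4,6-trimethoxybenzaldehyde
Product: 25 2,4,6-trimethoxyphenol
Conditions: H2O2 (30 %), H2SO4 (cat.), MeOH, rt
Reagents that add atoms: hydrogen peroxide, OO
Why: Acid-catalysed Dakin-type oxidation (Baeyer–Villiger aryl migration of the hydroperoxide adduct) is favoured by three donor methoxy groups, and methanol cleaves the formate in the same flask.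

Step 13
Reactants: 26 1-bromo-3,5-dimethoxybenzene
Product: 27 2-bromo-4,6-dimethoxybenzaldehyde
Conditions: POCl3, DMF, 0 to 90 °C; then ice/H2O
Reagents that add atoms: N,N-dimethylformamide, CN(C)C=O; water, O
Why: Vilsmeier–Haack formylation occurs para to one methoxy group and ortho to the other, next to bromine, rather than at the more crowded carbon between the two methoxy groups.

Step 14
Reactants: 25 2,4,6-trimethoxyphenol; 27 2-bromo-4,6-dimethoxybenzaldehyde
Product: 28 2,4-dimethoxy-6-(2,4,6-trimethoxyphenoxy)benzaldehyde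
Conditions: CuI (10 mol %), picolinic acid (20 mol %), K3PO4, DMSO, 90 °C, Ar
Reagents that add atoms: none
Why: Ullmann-type etherification in which the ortho formyl group activates the C–Br bond and the CuI/picolinic acid system accepts the 2,6-disubstituted phenol.

Step 15
Reactants: 28 2,4-dimethoxy-6-(2,4,6-trimethoxyphenoxy)benzaldehyde
Product: 30 2,4-dimethoxy-6-(2,4,6-trimethoxyphenoxy)phenol, via aryl formate 29 (not isolated)
Conditions: mCPBA, CH2Cl2, 0 °C to rt; wash (aq NaHCO3); then K2CO3 (cat.), MeOH, rt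
Reagents that add atoms: 3-chloroperbenzoic acid, OOC(=O)c1cccc(Cl)c1
Why: Baeyer–Villiger oxidation: the trioxygenated aryl group migrates in preference to hydrogen, and mild methanolysis of formate 29 gives the ring G phenol with its hydroxyl exactly where ring F must be attached.

Step 16
Reactants: 17 1-iodo-3,5-dimethoxybenzene
Product: 31 2-bromo-1-iodo-3,5-dimethoxybenzene
Conditions: NBS, MeCN, 0 °C to rt
Reagents that add atoms: N-bromosuccinimide, O=C1CCC(=O)N1Br
Why: Electrophilic aromatic bromination with the same orientation as in step 13 (para to one methoxy group, beside the halogen) installs the future biaryl handle next to the iodide.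

Step 17
Reactants: 30 2,4-dimethoxy-6-(2,4,6-trimethoxyphenoxy)phenol; 31 2-bromo-1-iodo-3,5-dimethoxybenzene
Product: 32 2-bromo-1-[2,4-dimethoxy-6-(2,4,6-trimethoxyphenoxy)phenoxy]-3,5-dimethoxybenzene
Conditions: CuI (10 mol %), picolinic acid (20 mol %), K3PO4, DMSO, 80 °C, Ar
Reagents that add atoms: none
Why: Chemoselective Ullmann-type etherification: monovalent copper engages C–I well before C–Br, so hindered phenol 30 is arylated at the iodide carbon and the bromide is kept for step 19.

Step 18
Reactants: 33 3,5-dimethoxyphenol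
Product: 34 1,3-dimethoxy-5-(methoxymethoxy)benzene
Conditions: NaH, MOMCl, THF, 0 °C
Reagents that add atoms: chloromethyl methyl ether, COCCl
Why: Williamson-type O-alkylation gives a protecting group that is also the strongest ortho-directing group of the ring for step 19.

Step 19
Reactants: 34 1,3-dimethoxy-5-(methoxymethoxy)benzene; 32 2-bromo-1-[2,4-dimethoxy-6-(2,4,6-trimethoxyphenoxy)phenoxy]-3,5-dimethoxybenzene
Product: 37 2,2',4,4'-tetramethoxy-6-(methoxymethoxy)-6'-[2,4-dimethoxy-6-(2,4,6-trimethoxyphenoxy)phenoxy]biphenyl, via aryllithium 35 (not isolated), via arylzinc chloride 36 (not isolated)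
Conditions: n-BuLi, THF, 0 °C to rt; ZnCl2, THF, 0 °C; then 32, Pd2(dba)3 (2.5 mol %), RuPhos (10 mol %), THF, 70 °C
Reagents that add atoms: none
Why: Directed ortho-lithiation between the MOM ether and a methoxy group, transmetalation and Negishi coupling: zerovalent palladium with a bulky dialkylbiarylphosphine is established for tetra-ortho-substituted biaryls, the arylzinc avoids the protodeboronation of 2,6-dialkoxyarylboronic acids, and the axis forms as a racemate.

Step 20
Reactants: 37 2,2',4,4'-tetramethoxy-6-(methoxymethoxy)-6'-[2,4-dimethoxy-6-(2,4,6-trimethoxyphenoxy)phenoxy]biphenyl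
Product: 38 2',4,4',6-tetramethoxy-6'-[2,4-dimethoxy-6-(2,4,6-trimethoxyphenoxy)phenoxy]biphenyl-2-ol (E–F–G–H phenol)
Conditions: HCl (cat.), MeOH, 50 °C
Reagents that add atoms: none
Why: Acid-catalysed transacetalisation removes the MOM group while aryl methyl ethers and diaryl ethers are untouched.

Step 21
Reactants: 38 E–F–G–H phenol; 23 4-(1,3-dioxolan-2-yl)-2,3-difluoro-5-methoxybenzaldehyde
Product: 40 3-fluoro-5-methoxy-2-(E–F–G–H aryloxy)benzene-1,4-dicarbaldehyde, via dioxolane 39 (not isolated)
Conditions: K2CO3, DMF, 110 °C; then aq HCl (2 M), THF, rt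
Reagents that add atoms: water, O
Why: Nucleophilic aromatic substitution (addition–elimination): only the fluoride ortho to the free formyl group of 23 is activated, since the other lies beside the masked aldehyde and meta to the free one, so the ring E oxygen lands on the correct carbon of ring D before mild acid unmasks the second formyl group.

Step 22
Reactants: 40 3-fluoro-5-methoxy-2-(E–F–G–H aryloxy)benzene-1,4-dicarbaldehyde; 19 9-bromo-4-(3,5-dimethoxyphenoxy)-3-ethoxy-1,7-dimethoxydibenzo[b,d]furan-8-ol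
Product: 41 5-methoxy-2-(E–F–G–H aryloxy)-3-(A–B–C aryloxy)benzene-1,4-dicarbaldehyde
Conditions: Cs2CO3, DMSO, 95 °C, Ar
Reagents that add atoms: none
Why: Second nucleophilic aromatic substitution: the remaining fluoride is now ortho to the liberated formyl group and is by far the best leaving group on ring D, so the ring C phenoxide enters beside the ring E ether with unambiguous regiochemistry, and the aryl bromide is inert in the absence of a metal.

Step 23
Reactants: 41 5-methoxy-2-(E–F–G–H aryloxy)-3-(A–B–C aryloxy)benzene-1,4-dicarbaldehyde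
Product: 43 5-methoxy-2-(E–F–G–H aryloxy)-3-(A–B–C aryloxy)benzene-1,4-diol, via bis-formate 42 (not isolated)
Conditions: mCPBA (3 equiv), CH2Cl2, 0 °C to rt; wash (aq NaHCO3); then K2CO3 (cat.), degassed MeOH, 0 °C, Ar
Reagents that add atoms: 3-chloroperbenzoic acid, OOC(=O)c1cccc(Cl)c1
Why: Double Baeyer–Villiger oxidation: each formyl group sits on a carbon with an ortho oxygen donor, so aryl migration gives bis-formate 42, and catalytic methanolysis under argon turns the two activating groups into the two para hydroxyls of ring D.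

Step 24
Reactants: 43 5-methoxy-2-(E–F–G–H aryloxy)-3-(A–B–C aryloxy)benzene-1,4-diol
Product: 44 dioxin-closed A–H octamer (14 OMe; 1 OEt on ring B; free ring D hydroxyl)
Conditions: CuI (20 mol %), N,N-dimethylglycine (40 mol %), Cs2CO3, degassed dioxane, 100 °C, Ar
Reagents that add atoms: none
Why: Intramolecular Ullmann-type etherification: only the hydroxyl flanked by the methoxy group lies ortho to the ring C ether and can reach the bay bromide through a six-membered transition state, so the dioxin closes in one orientation, and on the now electron-rich ring D no Smiles-type scrambling is possible.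

Step 25
Reactants: 44 dioxin-closed A–H octamer
Product: 45 CNP0192765.0
Conditions: BBr3 (excess), CH2Cl2, −78 °C to rt; then ice/H2O, Ar
Reagents that add atoms: none
Why: Exhaustive Lewis acid ether cleavage: BBr3 dealkylates the fourteen methyl ethers and the ethyl ether by bromide attack at the alkyl carbon, while the diaryl ether, dioxin, furan and biaryl bonds offer no such pathway.

**Compound list**
1 | 2-bromo-3-hydroxy-4-methoxybenzaldehyde | COc1ccc(C=O)c(Br)c1O | starting material
2 | potassium 3-bromo-2-formyl-4-hydroxy-5-methoxyphenyl sulfate | COc1cc(OS(=O)(=O)[O-])c(C=O)c(Br)c1O.[K+] | intermediate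
3 | 2-bromo-3,6-dihydroxy-4-methoxybenzaldehyde | COc1cc(O)c(C=O)c(Br)c1O | intermediate
4 | 3-(benzyloxy)-2-bromo-6-hydroxy-4-methoxybenzaldehyde | COc1cc(O)c(C=O)c(Br)c1OCc1ccccc1 | intermediate
5 | ethyl diazoacetate | CCOC(=O)C=[N+]=[N-] | starting material
6 | ethyl 5-(benzyloxy)-4-bromo-2-hydroxy-6-methoxy-2,3-dihydrobenzofuran-3-carboxylate (diastereomer mixture) | CCOC(=O)C1C(O)Oc2cc(OC)c(OCc3ccccc3)c(Br)c12 | intermediate
7 | ethyl 5-(benzyloxy)-4-bromo-6-methoxybenzofuran-3-carboxylate | CCOC(=O)c1coc2cc(OC)c(OCc3ccccc3)c(Br)c12 | intermediate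
8 | 5-(benzyloxy)-4-bromo-6-methoxybenzofuran-3-carboxylic acid | OC(=O)c1coc2cc(OC)c(OCc3ccccc3)c(Br)c12 | intermediate
9 | 5-(benzyloxy)-4-bromo-6-methoxybenzofuran-3-carbonyl chloride | ClC(=O)c1coc2cc(OC)c(OCc3ccccc3)c(Br)c12 | intermediate
10 | chromium hexacarbonyl Cr(CO)6 | O=C=[Cr](=C=O)(=C=O)(=C=O)(=C=O)=C=O | starting material
11 | disodium pentacarbonylchromate Na2Cr(CO)5 | [Na+].[Na+].O=C=[Cr-2](=C=O)(=C=O)(=C=O)=C=O | intermediate
12 | sodium pentacarbonyl{[5-(benzyloxy)-4-bromo-6-methoxybenzofuran-3-yl]carbonyl}chromate | [Na+].[O-]C(=[Cr](=C=O)(=C=O)(=C=O)(=C=O)=C=O)c1coc2cc(OC)c(OCc3ccccc3)c(Br)c12 | intermediate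
13 | pentacarbonyl{[5-(benzyloxy)-4-bromo-6-methoxybenzofuran-3-yl](methoxy)methylidene}chromium | COC(=[Cr](=C=O)(=C=O)(=C=O)(=C=O)=C=O)c1coc2cc(OC)c(OCc3ccccc3)c(Br)c12 | intermediate
14 | ethoxyacetylene | CCOC#C | starting material
15 | pentacarbonyl{3-[5-(benzyloxy)-4-bromo-6-methoxybenzofuran-3-yl]-1-ethoxy-3-methoxyprop-2-en-1-ylidene}chromium (alkene geometry undefined) | CCOC(=[Cr](=C=O)(=C=O)(=C=O)(=C=O)=C=O)C=C(OC)c1coc2cc(OC)c(OCc3ccccc3)c(Br)c12 | intermediate
16 | 8-(benzyloxy)-9-bromo-3-ethoxy-1,7-dimethoxydibenzo[b,d]furan-4-ol | COc1cc(OCC)c(O)c2oc3cc(OC)c(OCc4ccccc4)c(Br)c3c12 | intermediate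
17 | 1-iodo-3,5-dimethoxybenzene | COc1cc(I)cc(OC)c1 | starting material
18 | 8-(benzyloxy)-9-bromo-4-(3,5-dimethoxyphenoxy)-3-ethoxy-1,7-dimethoxydibenzo[b,d]furan | COc1cc(OC)cc(Oc2c(OCC)cc(OC)c3c2oc2cc(OC)c(OCc4ccccc4)c(Br)c23)c1 | intermediate
19 | 9-bromo-4-(3,5-dimethoxyphenoxy)-3-ethoxy-1,7-dimethoxydibenzo[b,d]furan-8-ol (A–B–C phenol) | COc1cc(OC)cc(Oc2c(OCC)cc(OC)c3c2oc2cc(OC)c(O)c(Br)c23)c1 | intermediate
20 | 2,3-difluoro-6-methoxybenzaldehyde | COc1ccc(F)c(F)c1C=O | starting material
21 | 2-(2,3-difluoro-6-methoxyphenyl)-1,3-dioxolane | COc1ccc(F)c(F)c1C1OCCO1 | intermediate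
22 | [4-(1,3-dioxolan-2-yl)-2,3-difluoro-5-methoxyphenyl]lithium | [Li]c1cc(OC)c(C2OCCO2)c(F)c1F | intermediate
23 | 4-(1,3-dioxolan-2-yl)-2,3-difluoro-5-methoxybenzaldehyde | COc1cc(C=O)c(F)c(F)c1C1OCCO1 | intermediate
24 | 2,4,6-trimethoxybenzaldehyde | COc1cc(OC)c(C=O)c(OC)c1 | starting material
25 | 2,4,6-trimethoxyphenol | COc1cc(OC)c(O)c(OC)c1 | intermediate
26 | 1-bromo-3,5-dimethoxybenzene | COc1cc(Br)cc(OC)c1 | starting material
27 | 2-bromo-4,6-dimethoxybenzaldehyde | COc1cc(Br)c(C=O)c(OC)c1 | intermediate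
28 | 2,4-dimethoxy-6-(2,4,6-trimethoxyphenoxy)benzaldehyde | COc1cc(OC)c(C=O)c(Oc2c(OC)cc(OC)cc2OC)c1 | intermediate
29 | 2,4-dimethoxy-6-(2,4,6-trimethoxyphenoxy)phenyl formate | COc1cc(OC)c(OC=O)c(Oc2c(OC)cc(OC)cc2OC)c1 | intermediate
30 | 2,4-dimethoxy-6-(2,4,6-trimethoxyphenoxy)phenol | COc1cc(OC)c(O)c(Oc2c(OC)cc(OC)cc2OC)c1 | intermediate
31 | 2-bromo-1-iodo-3,5-dimethoxybenzene | COc1cc(I)c(Br)c(OC)c1 | intermediate
32 | 2-bromo-1-[2,4-dimethoxy-6-(2,4,6-trimethoxyphenoxy)phenoxy]-3,5-dimethoxybenzene (F–G–H bromide) | COc1cc(OC)c(Br)c(Oc2c(OC)cc(OC)cc2Oc2c(OC)cc(OC)cc2OC)c1 | intermediate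
33 | 3,5-dimethoxyphenol | COc1cc(O)cc(OC)c1 | starting material
34 | 1,3-dimethoxy-5-(methoxymethoxy)benzene | COCOc1cc(OC)cc(OC)c1 | intermediate
35 | [2,4-dimethoxy-6-(methoxymethoxy)phenyl]lithium | [Li]c1c(OC)cc(OC)cc1OCOC | intermediate
36 | chloro[2,4-dimethoxy-6-(methoxymethoxy)phenyl]zinc | Cl[Zn]c1c(OC)cc(OC)cc1OCOC | intermediate
37 | 2,2',4,4'-tetramethoxy-6-(methoxymethoxy)-6'-[2,4-dimethoxy-6-(2,4,6-trimethoxyphenoxy)phenoxy]biphenyl (racemic axis) | COCOc1cc(OC)cc(OC)c1-c1c(OC)cc(OC)cc1Oc1c(OC)cc(OC)cc1Oc1c(OC)cc(OC)cc1OC | intermediate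
38 | 2',4,4',6-tetramethoxy-6'-[2,4-dimethoxy-6-(2,4,6-trimethoxyphenoxy)phenoxy]biphenyl-2-ol (E–F–G–H phenol, racemic axis) | Oc1cc(OC)cc(OC)c1-c1c(OC)cc(OC)cc1Oc1c(OC)cc(OC)cc1Oc1c(OC)cc(OC)cc1OC | intermediate
39 | 4-(1,3-dioxolan-2-yl)-3-fluoro-5-methoxy-2-(E–F–G–H aryloxy)benzaldehyde (aryloxy = O-linked residue of 38) | COc1cc(C=O)c(Oc2cc(OC)cc(OC)c2-c2c(OC)cc(OC)cc2Oc2c(OC)cc(OC)cc2Oc2c(OC)cc(OC)cc2OC)c(F)c1C1OCCO1 | intermediate
40 | 3-fluoro-5-methoxy-2-(E–F–G–H aryloxy)benzene-1,4-dicarbaldehyde | COc1cc(C=O)c(Oc2cc(OC)cc(OC)c2-c2c(OC)cc(OC)cc2Oc2c(OC)cc(OC)cc2Oc2c(OC)cc(OC)cc2OC)c(F)c1C=O | intermediate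
41 | 5-methoxy-2-(E–F–G–H aryloxy)-3-(A–B–C aryloxy)benzene-1,4-dicarbaldehyde (A–B–C aryloxy = O-linked residue of 19) | COc1cc(C=O)c(Oc2cc(OC)cc(OC)c2-c2c(OC)cc(OC)cc2Oc2c(OC)cc(OC)cc2Oc2c(OC)cc(OC)cc2OC)c(Oc2c(OC)cc3oc4c(Oc5cc(OC)cc(OC)c5)c(OCC)cc(OC)c4c3c2Br)c1C=O | intermediate
42 | 5-methoxy-2-(E–F–G–H aryloxy)-3-(A–B–C aryloxy)benzene-1,4-diyl diformate | COc1cc(OC=O)c(Oc2cc(OC)cc(OC)c2-c2c(OC)cc(OC)cc2Oc2c(OC)cc(OC)cc2Oc2c(OC)cc(OC)cc2OC)c(Oc2c(OC)cc3oc4c(Oc5cc(OC)cc(OC)c5)c(OCC)cc(OC)c4c3c2Br)c1OC=O | intermediate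
43 | 5-methoxy-2-(E–F–G–H aryloxy)-3-(A–B–C aryloxy)benzene-1,4-diol | COc1cc(O)c(Oc2cc(OC)cc(OC)c2-c2c(OC)cc(OC)cc2Oc2c(OC)cc(OC)cc2Oc2c(OC)cc(OC)cc2OC)c(Oc2c(OC)cc3oc4c(Oc5cc(OC)cc(OC)c5)c(OCC)cc(OC)c4c3c2Br)c1O | intermediate
44 | dioxin-closed A–H octamer: all hydroxyls of 45 as methyl ethers except ring B C3 (ethyl ether) and the ring D hydroxyl beside the ring E ether (free) | COc1cc(OC)cc(Oc2c(OCC)cc(OC)c3c2oc2cc(OC)c4c(c23)Oc2c(OC)cc(O)c(Oc3cc(OC)cc(OC)c3-c3c(OC)cc(OC)cc3Oc3c(OC)cc(OC)cc3Oc3c(OC)cc(OC)cc3OC)c2O4)c1 | intermediate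
45 | CNP0192765.0 | Oc1cc(O)cc(Oc2c(O)cc(O)c3c2oc2cc(O)c4c(c23)Oc2c(O)cc(O)c(Oc3cc(O)cc(O)c3-c3c(O)cc(O)cc3Oc3c(O)cc(O)cc3Oc3c(O)cc(O)cc3O)c2O4)c1 | target

**Step count**
Total step count: 25.
Longest linear sequence: 13 steps (steps 1–9, then 22–25).

**Steps most likely to fail**

Step 7.
- Risk: the electron-rich alkyne may oligomerise on the metal. The sequence may also stop after insertion, because the donor-stabilised carbene is slow to take up CO. Crowding by the peri bromine may retard ring closure and let five- or four-membered-ring channels compete.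
- Fallback (sets out from 7, rejoins at 15): the alkenylcarbene is made without alkyne insertion. Ester 7 is reduced with i-Bu2AlH to [5-(benzyloxy)-4-bromo-6-methoxybenzofuran-3-yl]methanol F1. MnO2 oxidation gives 5-(benzyloxy)-4-bromo-6-methoxybenzofuran-3-carbaldehyde F2, and the Ohira–Bestmann reagent homologates it to 5-(benzyloxy)-4-bromo-3-ethynyl-6-methoxybenzofuran F3. Deprotonation with LiN(i-Pr)2, addition to Cr(CO)6 and O-ethylation with Et3OBF4 give the alkynyl(ethoxy)carbene complex F4. Methanol (cat. NaOMe) adds to F4 in Michael fashion to give 15 as an isolable compound. Irradiation under CO then closes ring B to 16. Ring B still arises from a chromium carbene, one CO ligand and 6π closure onto furan C2.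

Step 22.
- Risk: addition of a doubly ortho-flanked phenoxide to a crowded, only moderately activated C–F bond may be too slow. Prolonged heating would then allow aryloxide exchange at the neighbouring ether carbon or degradation of the aldehydes.
- Fallback (sets out from 38, rejoins at 43): a bromoquinone takes the part of ring D, so both ethers form by addition–elimination near room temperature. Purchased 5-bromovanillin F5 is brominated (Br2, Fe powder, AcOH) to 5,6-dibromovanillin F6. Dakin oxidation (H2O2, aq NaOH) gives 2,3-dibromo-5-methoxybenzene-1,4-diol F7, and Ag2O gives 2,3-dibromo-5-methoxy-1,4-benzoquinone F8. The phenoxide of 38 (Cs2CO3, MeCN, 0 °C) displaces the bromide conjugated to the carbonyl that is not tied up as a vinylogous ester by the methoxy group. This gives the mono(aryloxy)bromoquinone F9. The phenoxide of 19 then displaces the second bromide at low temperature to give the bis(aryloxy)quinone F10. Exchange at the first ether carbon is disfavoured because the bromophenoxide of 19 is the better leaving group. Na2S2O4 reduces F10 to 43.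

Step 24.
- Risk: the hydroquinone may be re-oxidised under basic copper conditions, hydrodebromination may occur, and copper may engage the shielded bay C–Br bond only slowly.
- Fallback (sets out from 43, rejoins at 45): the redox-labile hydroquinone is removed first and the bond is then made by palladium catalysis. The less hindered hydroxyl (beside the ring D hydrogen) is methylated (MeI, 1 equiv, K2CO3, acetone) to give the monomethyl ether F11. Intramolecular C–O coupling through oxidative addition to zerovalent palladium (Pd(OAc)2, t-BuXPhos, K3PO4, toluene, 100 °C) gives the fully alkylated octamer F12. BBr3, as in step 25, converts F12 into 45.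

**Further compounds**
F1 | step 7 | [5-(benzyloxy)-4-bromo-6-methoxybenzofuran-3-yl]methanol | OCc1coc2cc(OC)c(OCc3ccccc3)c(Br)c12
F2 | step 7 | 5-(benzyloxy)-4-bromo-6-methoxybenzofuran-3-carbaldehyde | O=Cc1coc2cc(OC)c(OCc3ccccc3)c(Br)c12
F3 | step 7 | 5-(benzyloxy)-4-bromo-3-ethynyl-6-methoxybenzofuran | C#Cc1coc2cc(OC)c(OCc3ccccc3)c(Br)c12
F4 | step 7 | pentacarbonyl{3-[5-(benzyloxy)-4-bromo-6-methoxybenzofuran-3-yl]-1-ethoxyprop-2-yn-1-ylidene}chromium | CCOC(=[Cr](=C=O)(=C=O)(=C=O)(=C=O)=C=O)C#Cc1coc2cc(OC)c(OCc3ccccc3)c(Br)c12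
F5 | step 22 | 5-bromovanillin (purchased) | COc1cc(C=O)cc(Br)c1O
F6 | step 22 | 5,6-dibromovanillin (2,3-dibromo-4-hydroxy-5-methoxybenzaldehyde) | COc1cc(C=O)c(Br)c(Br)c1O
F7 | step 22 | 2,3-dibromo-5-methoxybenzene-1,4-diol | COc1cc(O)c(Br)c(Br)c1O
F8 | step 22 | 2,3-dibromo-5-methoxy-1,4-benzoquinone | COC1=CC(=O)C(Br)=C(Br)C1=O
F9 | step 22 | 3-bromo-5-methoxy-2-(E–F–G–H aryloxy)-1,4-benzoquinone | COC1=CC(=O)C(Oc2cc(OC)cc(OC)c2-c2c(OC)cc(OC)cc2Oc2c(OC)cc(OC)cc2Oc2c(OC)cc(OC)cc2OC)=C(Br)C1=O
F10 | step 22 | 5-methoxy-2-(E–F–G–H aryloxy)-3-(A–B–C aryloxy)-1,4-benzoquinone | COC1=CC(=O)C(Oc2cc(OC)cc(OC)c2-c2c(OC)cc(OC)cc2Oc2c(OC)cc(OC)cc2Oc2c(OC)cc(OC)cc2OC)=C(Oc2c(OC)cc3oc4c(Oc5cc(OC)cc(OC)c5)c(OCC)cc(OC)c4c3c2Br)C1=O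
F11 | step 24 | 4,6-dimethoxy-3-(E–F–G–H aryloxy)-2-(A–B–C aryloxy)phenol | COc1cc(OC)c(Oc2cc(OC)cc(OC)c2-c2c(OC)cc(OC)cc2Oc2c(OC)cc(OC)cc2Oc2c(OC)cc(OC)cc2OC)c(Oc2c(OC)cc3oc4c(Oc5cc(OC)cc(OC)c5)c(OCC)cc(OC)c4c3c2Br)c1O
F12 | step 24 | fully alkylated dioxin-closed A–H octamer (15 OMe; 1 OEt) | COc1cc(OC)cc(Oc2c(OCC)cc(OC)c3c2oc2cc(OC)c4c(c23)Oc2c(OC)cc(OC)c(Oc3cc(OC)cc(OC)c3-c3c(OC)cc(OC)cc3Oc3c(OC)cc(OC)cc3Oc3c(OC)cc(OC)cc3OC)c2O4)c1
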